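Plan – the nine phenols are taken back to methyl ethers and the ring A C4–styryl bond is cut to an aryl bromide plus 4-methoxystyrene (Mizoroki–Heck).
The dihydrofuran ring of unit 1 is cut at O1–C2 and C2–C3 together: C3 is ortho-hydroxybenzylic to ring A, so O1–C7a–C3a–C3 is a latent ortho-quinone methide (stored as a sulfone), and C2, a benzylic carbon on C7' of ring C, is a one-carbon sulfonium ylide.
Unit 2 is cut the same way (O1'–C2' and C2'–C3') into a ring C sulfone and a 2,4-dimethoxybenzyl ylide; the C7' bromide of ring C later becomes the ylide carbon.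
Forward: dihydrofuran ring of unit 2 (step 8), C7' bromide to CH2–S+ (steps 9–11), dihydrofuran ring of unit 1 (step 15), stilbene (step 16), ninefold ether cleavage (step 17).
Stereochemistry: C2' and C2 come from the C2-symmetric (2S,5S)-2,5-dimethylthiolane on each ylide, C3' and C3 follow as trans in the ring closures, and the E-alkene comes from the Heck step; using the same sulfide twice turns any wrong-enantiomer unit 2 into a separable diastereomer once the units are joined.

Key step: step 15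

Assumption: the face preference of the 2,5-dimethylthiolanium arylmethylide known from aldehyde epoxidation is taken to hold for addition to a quinone methide. Because the aryl group and the electrophile-derived carbon exchange CIP rank between an epoxide and a dihydrofuran, this calls for the (2S,5S)-sulfide to reach (S) at C2 and C2'; the antipodal diol would be used in step 1 should the sense prove opposite.

**Step 1**
Reactants: 1 (2R,5R)-hexane-2,5-diol
Product: 2 (2R,5R)-hexane-2,5-diyl dimethanesulfonate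
Conditions: MsCl, Et3N, CH2Cl2, 0 °C
Reagents that add atoms: methanesulfonyl chloride, CS(=O)(=O)Cl
Why: Mesylation of the two secondary alcohols takes place at oxygen, so both stereocentres are retained.

**Step 2**
Reactants: 2 (2R,5R)-hexane-2,5-diyl dimethanesulfonate
Product: 3 (2S,5S)-2,5-dimethylthiolane
Conditions: Na2S·9H2O, DMSO, rt; pentane extraction, distillation
Reagents that add atoms: sodium sulfide, [Na+].[Na+].[S-2]
Why: Double SN2 thioetherification (intermolecular, then 5-exo-tet) inverts both carbinol carbons, so the (2R,5R)-dimesylate should give the (2S,5S)-thiolane.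

**Step 3**
Reactants: 4 2,4-dimethoxybenzyl alcohol; 3 (2S,5S)-2,5-dimethylthiolane
Product: 5 (2S,5S)-1-[(2,4-dimethoxyphenyl)methyl]-2,5-dimethylthiolan-1-ium tetrafluoroborate
Conditions: 3 (1.5 equiv), HBF4·OEt2, CH2Cl2, 0 °C to rt; precipitation from Et2O
Reagents that add atoms: tetrafluoroboric acid (diethyl ether complex), [H+].F[B-](F)(F)F
Why: Acid-promoted SN1 S-alkylation: the electron-rich benzylic alcohol ionises and the sulfide traps the cation as its non-nucleophilic tetrafluoroborate, and since the two sulfur lone pairs of the C2-symmetric sulfide are homotopic a single salt forms.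

**Step 4**
Reactants: 6 2-bromo-5-methoxyphenol
Product: 8 3-bromo-2-hydroxy-6-methoxybenzaldehyde, via salicyl alcohol 7 (not isolated)
Conditions: MgCl2, Et3N, (CH2O)n, THF, reflux; 1 M HCl
Reagents that add atoms: paraformaldehyde (formaldehyde), C=O
Why: Magnesium-mediated ortho-formylation of a phenol (Casnati–Skattebøl reaction) delivers formaldehyde only ortho to the magnesium phenoxide, the one free ortho position lies between OH and OMe, and the salicyl alcohol is oxidised in the flask by a second formaldehyde through Oppenauer-type hydride transfer.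

**Step 5**
Reactants: 9 1-bromo-3,5-dimethoxybenzene
Product: 10 3,5-dimethoxyphenylmagnesium bromide (THF solution)
Conditions: Mg turnings, THF, reflux; solution titrated and kept under argon
Reagents that add atoms: magnesium, [Mg]
Why: Grignard reagent formation by insertion of magnesium into the aryl C–Br bond should be clean for this bromoarene, whose meta methoxy groups neither hinder nor chelate, and one titrated batch serves both arylations (steps 6 and 13).

**Step 6**
Reactants: 8 3-bromo-2-hydroxy-6-methoxybenzaldehyde; 10 3,5-dimethoxyphenylmagnesium bromide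
Product: 11 rac-6-bromo-2-[(3,5-dimethoxyphenyl)(hydroxy)methyl]-3-methoxyphenol
Conditions: 10 (2.3 equiv), THF, 0 °C to rt; aq. NH4Cl
Reagents that add atoms: none
Why: Grignard addition to the aldehyde after the first equivalent has deprotonated the phenol; the aryl bromide of 8 does not exchange with an arylmagnesium halide at this temperature, and the racemic carbinol centre is of no consequence because it is made planar in step 8.

**Step 7**
Reactants: 11 rac-6-bromo-2-[(3,5-dimethoxyphenyl)(hydroxy)methyl]-3-methoxyphenol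
Product: 12 rac-6-bromo-2-[(3,5-dimethoxyphenyl)(4-methylbenzenesulfonyl)methyl]-3-methoxyphenol
Conditions: p-TolSO2H, CH2Cl2, rt
Reagents that add atoms: p-toluenesulfinic acid, Cc1ccc(cc1)S(=O)O
Why: Acid-mediated benzylic substitution of the ortho-hydroxybenzhydrol by sulfinate (S-alkylation through the oxygen-stabilised benzylic cation) should give the bench-stable sulfone in which the quinone methide is stored.

**Step 8**
Reactants: 12 rac-6-bromo-2-[(3,5-dimethoxyphenyl)(4-methylbenzenesulfonyl)methyl]-3-methoxyphenol; 5 (2S,5S)-1-[(2,4-dimethoxyphenyl)methyl]-2,5-dimethylthiolan-1-ium tetrafluoroborate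
Product: 16 (2S,3S)-7-bromo-2-(2,4-dimethoxyphenyl)-3-(3,5-dimethoxyphenyl)-4-methoxy-2,3-dihydro-1-benzofuran, via ortho-quinone methide 13 (not isolated), via sulfonium ylide 14 (not isolated), via anti betaine 15 (not isolated)
Conditions: 5 (1.3 equiv), Cs2CO3, CH2Cl2, 0 °C to rt
Reagents that add atoms: none
Why: Base-mediated (4+1) annulation of an ortho-quinone methide with a sulfonium ylide: Cs2CO3 expels sulfinate from 12 and deprotonates 5, the ylide carbon adds to the methide carbon and the phenoxide closes the ring by 5-exo-tet displacement of the sulfide, with C2 set by the C2-symmetric thiolane that leaves one face of the ylide carbon open and C3 following as trans from the faster-closing anti betaine.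

**Step 9**
Reactants: 16 (2S,3S)-7-bromo-2-(2,4-dimethoxyphenyl)-3-(3,5-dimethoxyphenyl)-4-methoxy-2,3-dihydro-1-benzofuran
Product: 18 (2S,3S)-2-(2,4-dimethoxyphenyl)-3-(3,5-dimethoxyphenyl)-4-methoxy-2,3-dihydro-1-benzofuran-7-carbaldehyde, via aryllithium 17 (not isolated)
Conditions: n-BuLi, THF, −78 °C; DMF, −78 °C to 0 °C; aq. NH4Cl
Reagents that add atoms: N,N-dimethylformamide, CN(C)C=O
Why: Bromine–lithium exchange at −78 °C outruns any deprotonation and the aryllithium is formylated by DMF (Bouveault formylation), leaving both stereocentres untouched.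

**Step 10**
Reactants: 18 (2S,3S)-2-(2,4-dimethoxyphenyl)-3-(3,5-dimethoxyphenyl)-4-methoxy-2,3-dihydro-1-benzofuran-7-carbaldehyde
Product: 19 [(2S,3S)-2-(2,4-dimethoxyphenyl)-3-(3,5-dimethoxyphenyl)-4-methoxy-2,3-dihydro-1-benzofuran-7-yl]methanol
Conditions: NaBH4, MeOH/THF, 0 °C
Reagents that add atoms: none
Why: Borohydride reduction of the aryl aldehyde touches neither the ethers nor the two benzylic stereocentres.

**Step 11**
Reactants: 19 [(2S,3S)-2-(2,4-dimethoxyphenyl)-3-(3,5-dimethoxyphenyl)-4-methoxy-2,3-dihydro-1-benzofuran-7-yl]methanol; 3 (2S,5S)-2,5-dimethylthiolane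
Product: 20 (2S,5S)-1-{[(2S,3S)-2-(2,4-dimethoxyphenyl)-3-(3,5-dimethoxyphenyl)-4-methoxy-2,3-dihydro-1-benzofuran-7-yl]methyl}-2,5-dimethylthiolan-1-ium tetrafluoroborate
Conditions: 3 (2 equiv), HBF4·OEt2, CH2Cl2, −20 °C to 0 °C; precipitation from Et2O
Reagents that add atoms: tetrafluoroboric acid (diethyl ether complex), [H+].F[B-](F)(F)F
Why: Acid-promoted SN1 S-alkylation as in step 3: the benzylic cation, stabilised by the para methoxy group and the ortho ring oxygen of ring C, should be captured by the excess sulfide faster than by the electron-rich arenes, and any reversible opening at C2' recloses to the trans ring.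

**Step 12**
Reactants: 21 2-bromo-4,6-dimethoxybenzaldehyde
Product: 22 2-bromo-6-hydroxy-4-methoxybenzaldehyde
Conditions: BCl3, CH2Cl2, −78 °C to 0 °C; H2O
Reagents that add atoms: none
Why: Chelation-controlled demethylation: BCl3 bound to the aldehyde oxygen cleaves only the methyl ether ortho to the carbonyl through a six-membered boron chelate, and the para ether stays.

**Step 13**
Reactants: 22 2-bromo-6-hydroxy-4-methoxybenzaldehyde; 10 3,5-dimethoxyphenylmagnesium bromide
Product: 23 rac-3-bromo-2-[(3,5-dimethoxyphenyl)(hydroxy)methyl]-5-methoxyphenol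
Conditions: 10 (2.3 equiv), THF, 0 °C to rt; aq. NH4Cl
Reagents that add atoms: none
Why: Grignard addition to the aldehyde of the magnesium phenoxide, as in step 6; the racemic carbinol centre becomes planar in step 15.

**Step 14**
Reactants: 23 rac-3-bromo-2-[(3,5-dimethoxyphenyl)(hydroxy)methyl]-5-methoxyphenol
Product: 24 rac-3-bromo-2-[(3,5-dimethoxyphenyl)(4-methylbenzenesulfonyl)methyl]-5-methoxyphenol
Conditions: p-TolSO2H, CH2Cl2, rt
Reagents that add atoms: p-toluenesulfinic acid, Cc1ccc(cc1)S(=O)O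
Why: Acid-mediated benzylic substitution by sulfinate as in step 7, helped here by the para methoxy and ortho hydroxy groups of ring A that stabilise the benzylic cation.

**Step 15**
Reactants: 24 rac-3-bromo-2-[(3,5-dimethoxyphenyl)(4-methylbenzenesulfonyl)methyl]-5-methoxyphenol; 20 (2S,5S)-1-{[(2S,3S)-2-(2,4-dimethoxyphenyl)-3-(3,5-dimethoxyphenyl)-4-methoxy-2,3-dihydro-1-benzofuran-7-yl]methyl}-2,5-dimethylthiolan-1-ium tetrafluoroborate
Product: 28 (2S,3S)-4-bromo-2-[(2S,3S)-2-(2,4-dimethoxyphenyl)-3-(3,5-dimethoxyphenyl)-4-methoxy-2,3-dihydro-1-benzofuran-7-yl]-3-(3,5-dimethoxyphenyl)-6-methoxy-2,3-dihydro-1-benzofuran, via ortho-quinone methide 25 (not isolated), via sulfonium ylide 26 (not isolated), via anti betaine 27 (not isolated)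
Conditions: 24 (1.3 equiv), Cs2CO3, CH2Cl2, 0 °C to rt
Reagents that add atoms: none
Why: Cs2CO3 eliminates p-toluenesulfinate from the phenoxide of 24 to give ortho-quinone methide 25 and deprotonates salt 20 to ylide 26, whose carbon adds in a 1,4 sense to the exocyclic methide carbon (C2–C3 bond) to give betaine 27 with ring A rearomatised. The closest known reaction is the base-mediated (4+1) annulation of 2-(tosylalkyl)phenols with sulfonium ylides to trans-2,3-dihydrobenzofurans, and step 8 of this route rehearses it with the same sulfide. The dihydrofuran ring of unit 1 closes by 5-exo-tet SN2 attack of the ring A phenoxide on C2 with loss of the thiolane and inversion at C2 (O1–C2 bond). C2 is controlled by the (2S,5S)-thiolane: in the ylide the aryl group points away from the thiolane ring and the 2-methyl group cis to the ylide carbon blocks one face, so the methide is met on the other face whatever the distant stereocentres of unit 2 are, which after inversion corresponds to (S). C3 is controlled relative to C2, because the betaine that can close with the two aryl groups anti does so fastest and the trans ring is also the more stable one. The step needs C-alkylation rather than O-benzylation and an untouched aryl bromide: the phenoxide of 24 should lose sulfinate faster than it is benzylated, the quinone methide is a soft acceptor attacked only at carbon, and the C4 bromide is inert to carbonate.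

**Step 16**
Reactants: 28 (2S,3S)-4-bromo-2-[(2S,3S)-2-(2,4-dimethoxyphenyl)-3-(3,5-dimethoxyphenyl)-4-methoxy-2,3-dihydro-1-benzofuran-7-yl]-3-(3,5-dimethoxyphenyl)-6-methoxy-2,3-dihydro-1-benzofuran; 29 4-methoxystyrene
Product: 30 (2S,3S)-2-[(2S,3S)-2-(2,4-dimethoxyphenyl)-3-(3,5-dimethoxyphenyl)-4-methoxy-2,3-dihydro-1-benzofuran-7-yl]-3-(3,5-dimethoxyphenyl)-6-methoxy-4-[(E)-2-(4-methoxyphenyl)ethenyl]-2,3-dihydro-1-benzofuran
Conditions: Pd2(dba)3 (cat.), [(t-Bu)3PH]BF4 (cat.), Cy2NMe, 1,4-dioxane, 90 °C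
Reagents that add atoms: none
Why: Mizoroki–Heck reaction: zerovalent palladium carrying the bulky, electron-rich P(t-Bu)3 inserts into the hindered, electron-rich C4–Br bond, and syn carbopalladation at the terminal carbon of the styrene followed by syn β-hydride elimination should give the E-stilbene without touching the four stereocentres.

**Step 17**
Reactants: 30 (2S,3S)-2-[(2S,3S)-2-(2,4-dimethoxyphenyl)-3-(3,5-dimethoxyphenyl)-4-methoxy-2,3-dihydro-1-benzofuran-7-yl]-3-(3,5-dimethoxyphenyl)-6-methoxy-4-[(E)-2-(4-methoxyphenyl)ethenyl]-2,3-dihydro-1-benzofuran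
Product: 31 (2S,3S)-2-[(2S,3S)-2-(2,4-dihydroxyphenyl)-3-(3,5-dihydroxyphenyl)-4-hydroxy-2,3-dihydro-1-benzofuran-7-yl]-3-(3,5-dihydroxyphenyl)-4-[(E)-2-(4-hydroxyphenyl)ethenyl]-2,3-dihydro-1-benzofuran-6-ol (CNP0397447.1)
Conditions: BCl3 (excess), n-Bu4NI (excess), CH2Cl2, −78 °C to rt; cold pH 7 phosphate buffer
Reagents that add atoms: none
Why: Lewis acid/iodide cleavage of aryl methyl ethers: BCl3 activates each ether and iodide removes the methyl group by SN2, a milder regime than BBr3 that should spare the stilbene and the trans-2-aryl-2,3-dihydrobenzofurans, with no stereocentre touched and any ionisation at C2 or C2' reclosing to the trans rings.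

**Compound list**
1 | (2R,5R)-hexane-2,5-diol | C[C@@H](O)CC[C@@H](C)O | starting material
2 | (2R,5R)-hexane-2,5-diyl dimethanesulfonate | C[C@@H](OS(C)(=O)=O)CC[C@@H](C)OS(C)(=O)=O | intermediate
3 | (2S,5S)-2,5-dimethylthiolane | C[C@H]1CC[C@H](C)S1 | intermediate
4 | 2,4-dimethoxybenzyl alcohol | COc1ccc(CO)c(OC)c1 | starting material
5 | (2S,5S)-1-[(2,4-dimethoxyphenyl)methyl]-2,5-dimethylthiolan-1-ium tetrafluoroborate | C[C@H]1CC[C@H](C)[S+]1Cc1ccc(OC)cc1OC.F[B-](F)(F)F | intermediate
6 | 2-bromo-5-methoxyphenol | COc1ccc(Br)c(O)c1 | starting material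
7 | 6-bromo-2-(hydroxymethyl)-3-methoxyphenol (salicyl alcohol, formed in the flask) | COc1ccc(Br)c(O)c1CO | intermediate
8 | 3-bromo-2-hydroxy-6-methoxybenzaldehyde | COc1ccc(Br)c(O)c1C=O | intermediate
9 | 1-bromo-3,5-dimethoxybenzene | COc1cc(Br)cc(OC)c1 | starting material
10 | 3,5-dimethoxyphenylmagnesium bromide (THF solution) | COc1cc([Mg]Br)cc(OC)c1 | intermediate
11 | rac-6-bromo-2-[(3,5-dimethoxyphenyl)(hydroxy)methyl]-3-methoxyphenol | COc1ccc(Br)c(O)c1C(O)c1cc(OC)cc(OC)c1 | intermediate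
12 | rac-6-bromo-2-[(3,5-dimethoxyphenyl)(4-methylbenzenesulfonyl)methyl]-3-methoxyphenol | COc1ccc(Br)c(O)c1C(c1cc(OC)cc(OC)c1)S(=O)(=O)c1ccc(C)cc1 | intermediate
13 | 2-bromo-6-[(3,5-dimethoxyphenyl)methylidene]-5-methoxycyclohexa-2,4-dien-1-one (ring C ortho-quinone methide, formed in the flask) | O=C1C(Br)=CC=C(OC)C1=Cc1cc(OC)cc(OC)c1 | intermediate
14 | (2,4-dimethoxyphenyl)[(2S,5S)-2,5-dimethylthiolan-1-ium-1-yl]methanide (ylide, formed in the flask) | C[C@H]1CC[C@H](C)[S+]1[CH-]c1ccc(OC)cc1OC | intermediate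
15 | 6-bromo-2-[(1S,2R)-2-(2,4-dimethoxyphenyl)-1-(3,5-dimethoxyphenyl)-2-[(2S,5S)-2,5-dimethylthiolan-1-ium-1-yl]ethyl]-3-methoxyphenolate (anti betaine, formed in the flask) | [O-]c1c(Br)ccc(OC)c1[C@H](c1cc(OC)cc(OC)c1)[C@H](c1ccc(OC)cc1OC)[S+]1[C@@H](C)CC[C@@H]1C | intermediate
16 | (2S,3S)-7-bromo-2-(2,4-dimethoxyphenyl)-3-(3,5-dimethoxyphenyl)-4-methoxy-2,3-dihydro-1-benzofuran | Brc1ccc(OC)c2c1O[C@H](c1ccc(OC)cc1OC)[C@H]2c1cc(OC)cc(OC)c1 | intermediate
17 | [(2S,3S)-2-(2,4-dimethoxyphenyl)-3-(3,5-dimethoxyphenyl)-4-methoxy-2,3-dihydro-1-benzofuran-7-yl]lithium (formed in the flask) | [Li]c1ccc(OC)c2c1O[C@H](c1ccc(OC)cc1OC)[C@H]2c1cc(OC)cc(OC)c1 | intermediate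
18 | (2S,3S)-2-(2,4-dimethoxyphenyl)-3-(3,5-dimethoxyphenyl)-4-methoxy-2,3-dihydro-1-benzofuran-7-carbaldehyde | O=Cc1ccc(OC)c2c1O[C@H](c1ccc(OC)cc1OC)[C@H]2c1cc(OC)cc(OC)c1 | intermediate
19 | [(2S,3S)-2-(2,4-dimethoxyphenyl)-3-(3,5-dimethoxyphenyl)-4-methoxy-2,3-dihydro-1-benzofuran-7-yl]methanol | OCc1ccc(OC)c2c1O[C@H](c1ccc(OC)cc1OC)[C@H]2c1cc(OC)cc(OC)c1 | intermediate
20 | (2S,5S)-1-{[(2S,3S)-2-(2,4-dimethoxyphenyl)-3-(3,5-dimethoxyphenyl)-4-methoxy-2,3-dihydro-1-benzofuran-7-yl]methyl}-2,5-dimethylthiolan-1-ium tetrafluoroborate | C[C@H]1CC[C@H](C)[S+]1Cc1ccc(OC)c2c1O[C@H](c1ccc(OC)cc1OC)[C@H]2c1cc(OC)cc(OC)c1.F[B-](F)(F)F | intermediate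
21 | 2-bromo-4,6-dimethoxybenzaldehyde | O=Cc1c(Br)cc(OC)cc1OC | starting material
22 | 2-bromo-6-hydroxy-4-methoxybenzaldehyde | O=Cc1c(Br)cc(OC)cc1O | intermediate
23 | rac-3-bromo-2-[(3,5-dimethoxyphenyl)(hydroxy)methyl]-5-methoxyphenol | Oc1cc(OC)cc(Br)c1C(O)c1cc(OC)cc(OC)c1 | intermediate
24 | rac-3-bromo-2-[(3,5-dimethoxyphenyl)(4-methylbenzenesulfonyl)methyl]-5-methoxyphenol | Oc1cc(OC)cc(Br)c1C(c1cc(OC)cc(OC)c1)S(=O)(=O)c1ccc(C)cc1 | intermediate
25 | 5-bromo-6-[(3,5-dimethoxyphenyl)methylidene]-3-methoxycyclohexa-2,4-dien-1-one (ring A ortho-quinone methide, formed in the flask) | O=C1C=C(OC)C=C(Br)C1=Cc1cc(OC)cc(OC)c1 | intermediate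
26 | [(2S,3S)-2-(2,4-dimethoxyphenyl)-3-(3,5-dimethoxyphenyl)-4-methoxy-2,3-dihydro-1-benzofuran-7-yl][(2S,5S)-2,5-dimethylthiolan-1-ium-1-yl]methanide (ylide, formed in the flask) | C[C@H]1CC[C@H](C)[S+]1[CH-]c1ccc(OC)c2c1O[C@H](c1ccc(OC)cc1OC)[C@H]2c1cc(OC)cc(OC)c1 | intermediate
27 | 3-bromo-2-[(1S,2R)-2-[(2S,3S)-2-(2,4-dimethoxyphenyl)-3-(3,5-dimethoxyphenyl)-4-methoxy-2,3-dihydro-1-benzofuran-7-yl]-1-(3,5-dimethoxyphenyl)-2-[(2S,5S)-2,5-dimethylthiolan-1-ium-1-yl]ethyl]-5-methoxyphenolate (anti betaine, formed in the flask) | [O-]c1cc(OC)cc(Br)c1[C@H](c1cc(OC)cc(OC)c1)[C@H](c1ccc(OC)c2c1O[C@H](c1ccc(OC)cc1OC)[C@H]2c1cc(OC)cc(OC)c1)[S+]1[C@@H](C)CC[C@@H]1C | intermediate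
28 | (2S,3S)-4-bromo-2-[(2S,3S)-2-(2,4-dimethoxyphenyl)-3-(3,5-dimethoxyphenyl)-4-methoxy-2,3-dihydro-1-benzofuran-7-yl]-3-(3,5-dimethoxyphenyl)-6-methoxy-2,3-dihydro-1-benzofuran | Brc1cc(OC)cc2c1[C@H](c1cc(OC)cc(OC)c1)[C@@H](c1ccc(OC)c3c1O[C@H](c1ccc(OC)cc1OC)[C@H]3c1cc(OC)cc(OC)c1)O2 | intermediate
29 | 4-methoxystyrene | C=Cc1ccc(OC)cc1 | starting material
30 | (2S,3S)-2-[(2S,3S)-2-(2,4-dimethoxyphenyl)-3-(3,5-dimethoxyphenyl)-4-methoxy-2,3-dihydro-1-benzofuran-7-yl]-3-(3,5-dimethoxyphenyl)-6-methoxy-4-[(E)-2-(4-methoxyphenyl)ethenyl]-2,3-dihydro-1-benzofuran | COc1ccc(/C=C/c2cc(OC)cc3c2[C@H](c2cc(OC)cc(OC)c2)[C@@H](c2ccc(OC)c4c2O[C@H](c2ccc(OC)cc2OC)[C@H]4c2cc(OC)cc(OC)c2)O3)cc1 | intermediate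
31 | (2S,3S)-2-[(2S,3S)-2-(2,4-dihydroxyphenyl)-3-(3,5-dihydroxyphenyl)-4-hydroxy-2,3-dihydro-1-benzofuran-7-yl]-3-(3,5-dihydroxyphenyl)-4-[(E)-2-(4-hydroxyphenyl)ethenyl]-2,3-dihydro-1-benzofuran-6-ol (CNP0397447.1) | Oc1ccc(/C=C/c2cc(O)cc3c2[C@H](c2cc(O)cc(O)c2)[C@@H](c2ccc(O)c4c2O[C@H](c2ccc(O)cc2O)[C@H]4c2cc(O)cc(O)c2)O3)cc1 | target

**Total step count:** 17
**Longest linear sequence:** 10 steps (from 6 through steps 4, 6–11 and 15–17; the chains from 1 through steps 1–3, 8–11 and 15–17 and from 9 through steps 5–11 and 15–17 are equally long)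

**Steps most likely to fail**

1. Step 15. The ylide carbon may be met on both faces, or the betaine may revert before it closes, so that the two trans diastereomers at unit 1 form without useful preference; benzylation of the phenoxide oxygen by the sulfonium salt would add to the loss. Fallback (stereocontrol by separation in place of reagent control): setting out from alcohol 19, tetrahydrothiophene and HBF4·OEt2 in CH2Cl2 should give the salt 1-{[(2S,3S)-2-(2,4-dimethoxyphenyl)-3-(3,5-dimethoxyphenyl)-4-methoxy-2,3-dihydro-1-benzofuran-7-yl]methyl}thiolan-1-ium tetrafluoroborate F1. Annulation of F1 with sulfone 24 under Cs2CO3 in CH2Cl2 should give 28 together with its (2R,3R)-unit 1 diastereomer F2. Because unit 2 is already a single enantiomer the two are diastereomers, to be separated on silica or by crystallisation; the route is rejoined at 28.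

2. Step 8. Face selection at the electron-rich 2,4-dimethoxybenzyl ylide may be too weak to give unit 2 in high enantiomeric purity, and the labile salt 5 may ionise and benzylate the phenoxide instead of forming the ylide. Fallback (racemic annulation and resolution in place of asymmetric induction): setting out from 4 and 12, alcohol 4 with tetrahydrothiophene and HBF4·OEt2 should give 1-[(2,4-dimethoxyphenyl)methyl]thiolan-1-ium tetrafluoroborate F3. Annulation of F3 with sulfone 12 under Cs2CO3 should give rac-trans-7-bromo-2-(2,4-dimethoxyphenyl)-3-(3,5-dimethoxyphenyl)-4-methoxy-2,3-dihydro-1-benzofuran F4. Preparative chromatography of F4 on a cellulose tris(3,5-dimethylphenylcarbamate) phase (supercritical CO2/MeOH) should deliver the (2S,3S)-enantiomer; the route is rejoined at 16.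

3. Step 17. During the ninefold ether cleavage the electron-rich stilbene may be protonated and captured by the neighbouring C3 resorcinol ring (seven-membered ring closure), the C2'–O1' bond next to the 2,4-dioxygenated ring may ionise, or cleavage may stop short. Fallback (ether cleavage before the alkene is present, then a base-labile protecting group): setting out from bromide 28, BBr3 in CH2Cl2 (−78 °C to rt) should give the octaphenol bromide F5. Ac2O in pyridine should give the octaacetate F6. Mizoroki–Heck coupling of F6 with commercial 4-acetoxystyrene under the conditions of step 16 should give the nonaacetate F7. K2CO3 in degassed MeOH at 0 °C, followed by buffering to pH 6, should remove all acetates; the route is rejoined at 31.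

**Further compounds**
F1 | step 15 | 1-{[(2S,3S)-2-(2,4-dimethoxyphenyl)-3-(3,5-dimethoxyphenyl)-4-methoxy-2,3-dihydro-1-benzofuran-7-yl]methyl}thiolan-1-ium tetrafluoroborate | C1CC[S+](C1)Cc1ccc(OC)c2c1O[C@H](c1ccc(OC)cc1OC)[C@H]2c1cc(OC)cc(OC)c1.F[B-](F)(F)F
F2 | step 15 | (2R,3R)-4-bromo-2-[(2S,3S)-2-(2,4-dimethoxyphenyl)-3-(3,5-dimethoxyphenyl)-4-methoxy-2,3-dihydro-1-benzofuran-7-yl]-3-(3,5-dimethoxyphenyl)-6-methoxy-2,3-dihydro-1-benzofuran | Brc1cc(OC)cc2c1[C@@H](c1cc(OC)cc(OC)c1)[C@H](c1ccc(OC)c3c1O[C@H](c1ccc(OC)cc1OC)[C@H]3c1cc(OC)cc(OC)c1)O2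
F3 | step 8 | 1-[(2,4-dimethoxyphenyl)methyl]thiolan-1-ium tetrafluoroborate | COc1ccc(C[S+]2CCCC2)c(OC)c1.F[B-](F)(F)F
F4 | step 8 | rac-trans-7-bromo-2-(2,4-dimethoxyphenyl)-3-(3,5-dimethoxyphenyl)-4-methoxy-2,3-dihydro-1-benzofuran (1:1 mixture of the 2S,3S and 2R,3R enantiomers) | Brc1ccc(OC)c2c1O[C@H](c1ccc(OC)cc1OC)[C@H]2c1cc(OC)cc(OC)c1.Brc1ccc(OC)c2c1O[C@@H](c1ccc(OC)cc1OC)[C@@H]2c1cc(OC)cc(OC)c1
F5 | step 17 | (2S,3S)-4-bromo-2-[(2S,3S)-2-(2,4-dihydroxyphenyl)-3-(3,5-dihydroxyphenyl)-4-hydroxy-2,3-dihydro-1-benzofuran-7-yl]-3-(3,5-dihydroxyphenyl)-2,3-dihydro-1-benzofuran-6-ol | Brc1cc(O)cc2c1[C@H](c1cc(O)cc(O)c1)[C@@H](c1ccc(O)c3c1O[C@H](c1ccc(O)cc1O)[C@H]3c1cc(O)cc(O)c1)O2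
F6 | step 17 | octaacetate of F5 (all eight phenols acetylated) | Brc1cc(OC(C)=O)cc2c1[C@H](c1cc(OC(C)=O)cc(OC(C)=O)c1)[C@@H](c1ccc(OC(C)=O)c3c1O[C@H](c1ccc(OC(C)=O)cc1OC(C)=O)[C@H]3c1cc(OC(C)=O)cc(OC(C)=O)c1)O2
F7 | step 17 | nonaacetate of 31 (all nine phenols acetylated, E-alkene) | CC(=O)Oc1ccc(/C=C/c2cc(OC(C)=O)cc3c2[C@H](c2cc(OC(C)=O)cc(OC(C)=O)c2)[C@@H](c2ccc(OC(C)=O)c4c2O[C@H](c2ccc(OC(C)=O)cc2OC(C)=O)[C@H]4c2cc(OC(C)=O)cc(OC(C)=O)c2)O3)cc1
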